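The runs are calculated from invented constants; noise was put on by code.

6 questions stand on the bench, and behind them lies one decision: which flask I charge next, and what I leave as it is.

| flask | substrate | partner | free catalyst | temperature | remark | time |
|---|---|---|---|---|---|---|
| ash | 11 mM | 13.2 mM | 55 µM | 35 °C | run made earlier |  |
| larch | 11 mM | 13.2 mM | 28 µM | 46 °C | run made earlier |  |
| maple | 11 mM | 13.2 mM | 41 µM | 35 °C | run made earlier |  |
| birch | 22 mM | 13.2 mM | 55 µM | 46 °C | run made earlier |  |
| noon | 11 mM | 13.2 mM (in portions, 2, over 5.0 h) | 55 µM | 40 °C | first portion at the start, last at 5.0 h | 8.0 h |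
| midnight | 11 mM | 13.2 mM (fed, over 5.0 h) | 55 µM |  | the addition at 10 °C, then warmed to 40 °C; the feed brings no volume worth counting | 8.0 h |
| winter | 11 mM (fed, over 30 min) | 13.2 mM | 55 µM | 40 °C | all else is in the flask from the start; the feed brings no volume worth counting | 8.0 h |
| dawn | 11 mM | 13.2 mM | 55 µM | 40 °C | everything together at the start | 8.0 h |
| summer | 11 mM | 13.2 mM (fed, over 5.0 h) | 55 µM | 40 °C | all else is in the flask from the start; the feed brings no volume worth counting | 8.0 h |

| ash: time / h | ash: target / % | larch: time / h | larch: target / % | maple: time / h | maple: target / % | birch: time / h | birch: target / % |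
|---|---|---|---|---|---|---|---|
| 2.00 | 30.1 | 0.833 | 12.6 | 0.833 | 12.5 | 0.833 | 11.9 |
| 4.00 | 41.8 | 2.50 | 15.6 | 2.50 | 26.4 | 2.50 | 13.2 |
| 6.00 | 42.6 | 4.00 | 13.1 | 4.00 | 33.0 | 4.00 | 10.9 |
| 8.00 | 42.0 | 6.00 | 10.6 | 6.00 | 34.9 | 6.00 | 9.2 |

(scatter of a reading: 0.5 percentage points)

- which flask leads in amount of target, in percent of the substrate charged ("all alike" within 1.5 percentage points) (noon / midnight / winter / dawn / summer / all alike)
- how much target is there at the end, in percent of the substrate charged: noon
- how much target is there at the end, in percent of the substrate charged: midnight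
- how much target is there at the end, in percent of the substrate charged: winter
- how much target is there at the end, in percent of the substrate charged: dawn
- how much target is there at the end, in percent of the substrate charged: summer



I suppose that each target costs one partner, that partner not ending in target is lost by a side route, and that both routes are first order in partner, which no run tests. At a plateau, target made divided by partner lost is then the ratio of the two rates. The clock drops out of that ratio, and it should scale with the free catalyst charged. In ash, the reading at 6.00 h gives 4.69 mM of target from 13.2 mM of partner, so the ratio is 0.550, or 10.0 mM⁻¹ per catalyst. Maple, with less catalyst, gives 10.0 mM⁻¹, the same within the scatter.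

At 46 °C I use the peak readings, which a later loss of target lowers. Larch gives 5.34 mM⁻¹, and birch, with twice the substrate, gives 5.13 mM⁻¹. Interpolating the logarithm between ash and larch, each at its own temperature, to 40 °C gives 7.52 mM⁻¹. With 55 µM of catalyst, the partner odds, a selectivity factor between target made and partner lost, are 0.414. For dawn I reckon 35.1% of the substrate made as target, before any later loss.

So I leave substrate at 11 mM and catalyst at 55 µM and charge midnight next: its partner goes in at 10 °C, and the odds per catalyst read higher at 35 °C than at 46 °C. But 10 °C lies below my readings, so I trust the direction and not a size.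

The forecast also names midnight, with 17% for noon, 35% for midnight, 29% for winter, 32% for dawn and 9% for summer, holding that “Slow partner feeds starve the reaction”. My figure for dawn stands above its figure, since mine counts target before loss.

The flasks end at 35.2% for noon, 39.4% for midnight, 29.2% for winter, 29.6% for dawn and 36.9% for summer, so midnight leads.

    substrate + free catalyst → catalyst intermediate A (k = 139 M⁻¹ s⁻¹, Ea = 35.0 kJ mol⁻¹)
    partner + catalyst intermediate A ⇌ catalyst intermediate B (K = 97.2 M⁻¹, k = 5.14 M⁻¹ s⁻¹, Ea = 39.0 kJ mol⁻¹, ΔH = −36.0 kJ mol⁻¹)
    catalyst intermediate B → free catalyst + target (k = 0.0408 s⁻¹, Ea = 78.0 kJ mol⁻¹)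
    catalyst intermediate B → spent catalyst (k = 2.81 × 10⁻⁵ s⁻¹, Ea = 110 kJ mol⁻¹)
    target ⇌ isomer of the product (K = 12.0, k = 1.45 × 10⁻⁵ s⁻¹, Ea = 109 kJ mol⁻¹, ΔH = −26.0 kJ mol⁻¹)
    partner → decomposed reagent (k = 1.65 × 10⁻⁴ s⁻¹, Ea = 98.0 kJ mol⁻¹)
    (constants at 40 °C)

At 8.00 h midnight holds 7.63 mM of decomposed reagent against 8.58 mM in dawn. Counting target and isomer of the product together as made, midnight's odds are 0.637 and those of summer, fed at 40 °C throughout, are 0.643, about the same and both above the 0.414 I reckoned. The neighbour flask, midnight with 33 mM of partner, takes the same quantity: 0.414 puts 87.8% of the substrate into target and isomer, and that flask holds 82.2%, of which target is 73.9%.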